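## Structural features

The target is a longipinane diester, numbered here C1–C11. It is a 3-methylcyclohex-2-enone (C1 ketone, C2=C3, C4, C10, C11) whose C4 and C11 are bridged by C5, so that C4–C5–C11–C10 is a cyclobutane and the six-membered ring plus C5 is a bicyclo[3.1.1]heptenone. A four-carbon chain, C6 (gem-dimethyl), C7, C8, C9, links C5 to the methyl-bearing quaternary C10 on the cyclobutane face opposite the C1–C3 bridge. This closes two seven-membered rings (through C4 or through C11) and fixes the relative configuration of the contiguous centres C4, C5, C10 and C11 by topology. The open stereochemical questions are therefore the absolute sense of the cage, C7 (isovalerate, on the face of the C10 methyl) and C9 (tiglate, 1,3-trans to C7 and next to C10). Fragile elements are the (E)-tigloyl alkene, the two secondary esters flanking C8, the γ-hydrogen at C4 of the enone, and the cyclobutane bonds C11–C5 and C11–C10, which are aligned with the C1 carbonyl π system and open whenever C1 becomes a ketyl or C11 a carbanion. The difficulty lies in the C5–C11 bond: C5 is a neopentylic, unactivated methylene and C11 is a bridgehead that cannot be enolised, so displacement and enolate chemistry are closed. The plan uses the fact that C11 is α to C1: in a cis-fused bicyclic precursor C11 can be a second carbonyl, and in the half-chair that holds C5 pseudo-axial on C4 its oxygen lies 1,5 to a C5 hydrogen (O, C11, C10, C4, C5, H), with the radical pair already placed for a 1,3-diaxial closure.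

## Logic of the disconnections

**24 to 22 (through 23).** The C11–H bond is traced back to a C11–O bond, because the key step can only leave C11 as a tertiary alcohol. The bridgehead C–O bond lies in the nodal plane of the C1 carbonyl, so electron-transfer cleavage of the α-ketol has no overlap and would instead break the aligned cyclobutane bonds; the enolate it would need is a bridgehead alkene. The forward step must therefore pass through a bridgehead σ-radical, which 23 provides.

**22 to 21.** The C5–C11 bond is cut. This removes the four-membered ring and the centres C5 and C11 and leaves a cis-fused bicycle. The forward step is a 1,5-hydrogen transfer to the C11 oxygen and closure of the 1,4-biradical. The configurations at C4, C7 and C10 drawn for this precursor/product pair agree with 24, so no descriptor needed changing. The change is at C9: a C9 carbonyl in 21 was rejected because the photoproduct would then be a 2-acylcyclobutanol, which opens by retro-aldol cleavage of C10–C11 with release of ring strain, and the dione stage would contain a base-labile β-acyloxy ketone. C9 is therefore carried as its final tiglate.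

**21 to 18 (through 20 and 19).** The C11=O and C1=O bonds are removed in turn. Both oxygens come from C–H bonds of a plain cyclohexene, so no functionality has to be carried through the ring-forming steps. The forward steps must oxidise the C1 methylene and not C4–H or the C3 methyl, and must enolise C11 kinetically without touching the esters or C4–H.

**18 to 15 and 16.** The C9–O acyl bond is cut. The tiglate is put on late enough to avoid the organometallic and hydride steps and early enough to mask C9–OH during the oxidations. The demand is esterification of a neopentylic secondary alcohol without E/Z loss (through 17).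

**15 to 13 and 14.** The C7–O acyl bond and the C9–H bond are cut together. One step then sets C9 trans to C7 and tells the two oxygens apart. It needs intramolecular hydride delivery across the seven-membered ring.

**13 to 11 (through 12).** The C7–O bond is cut back to an enone β-carbon. Both C7 epimers of an aldol would converge on 11, so C7 is set by a face-selective conjugate borylation and not by a ring-closing aldol of unknown selectivity.

**11 to 9 (through 10).** The C7=C8 bond is cut to a keto aldehyde in which the ketone enolises only at C8 and the aldehyde not at all. The only demand is seven-membered ring closure over dimerisation.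

**9 to 6 (through 8 and 7).** The C8–C9 bond (a methyl addition) and two oxidation levels are removed. This exposes an α-methyl aldehyde, the best-behaved dienophile class for catalytic asymmetric cycloaddition.

**6 to 5 and 3.** The C4–C10 and C1–C11 bonds are cut (Diels–Alder). The step creates the six-membered ring and the C4/C10 pair in absolute and relative terms. It needs "ortho" orientation against the opposing 2-methyl group, endo placement of the formyl group and one enal face.

**5 to 4, then to 2 and 3, then to 1.** The C1=C2 bond (methylenation) and the C3=C4 bond (cross-metathesis with the same enal, 3) are cut, then the O–Si bond. The (E)-geometry of C3=C4 is the only demand, and metathesis to a trisubstituted enal meets it.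

## Other disconnections considered

**Alternative 1:** The cut removes C5–C11, C5–C6 and C4–C10 at once and returns to acyclic (2E,6E)-farnesyl diphosphate A1. The forward step is an enzyme-steered cationic cascade in a magnesium-dependent synthase that gives α-longipinene A2.
- In favour: the whole tricyclic skeleton and all four cage stereocentres arise in one operation from an achiral, fermentable substrate, with enantiocontrol built in. In skeletal step economy this is better than the chosen plan.
- Against it here: A2 carries no oxygen. C1 is an allylic methylene and could be oxidised, but C7 and C9 are unactivated ring methylenes that would have to be hydroxylated with the right regiochemistry, trans to each other, and then told apart for two different esters. That would need dedicated hydroxylases, and synthases of this family tend to give product mixtures.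
- Comparison: on structure the chosen plan brings the C7 and C9 oxygens in from the start; on mechanism a cation cascade replaces a radical pair; on step economy the alternative is shorter to the skeleton and longer, and unpredictable, after it.

**Alternative 2:** The cut removes C5–C6 and C9–C10, so the seven-membered ring is formed across an existing cyclobutane. Forward, iron-carbonyl reduction of dibromocyclobutanone A3 gives a four-membered oxyallyl cation that adds (4+3) to alkoxy silyloxy diene A4 to give bicyclo[4.1.1]octenone A5.
- In favour: no four-membered ring has to be made, so neither a photochemical step nor a bridgehead deoxygenation is needed. On this point it is the equal or the better of the chosen plan. It is convergent, and C7 and C9 arrive oxygenated.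
- Against it here: an oxyallyl cation inside a four-membered ring is strained and prone to ring contraction. The cycloaddition must bond the methyl-bearing C10 and the fully substituted diene terminus C6, the worst steric case. The pairing of termini and the C9/C11 relationship are not controlled, and the product is racemic. After A5 the six-membered ring must still be annulated from the C11 ester and the bridging C4 ketone, the C7 carbonyl reduced with control, and the C9 ether exchanged for the tiglate.
- Comparison: on structure it makes the seven-membered ring last and the chosen plan makes the cyclobutane last; on mechanism a cationic cycloaddition replaces hydrogen transfer and radical coupling; on step economy the core comes sooner but the total is probably no shorter, and enantiocontrol is missing.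

**Alternative 3:** The cut removes C1–C11 and C4–C5 in a norbornene that holds a temporary C1–C10 bond. Forward, the (E)-alkenylboronate of tethered silyloxycyclopentadiene A6 adds across C1 and C4 to give norbornene A7; a 1,2-shift of C10 from C1 to C11 with loss of boron then collapses the C1 silyl ether to the ketone.
- In favour: cyclopentadiene cycloadditions are fast and predictable, the six- and seven-membered rings and C4, C5 and C11 are set together, and the shift delivers C11–H directly with inversion. Avoiding the bridgehead C–O removal makes its endgame better than that of the chosen plan, and it is thermal.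
- Against it here: A6 is itself a demanding target (a 5,5-disubstituted cyclopentadiene with the C10 quaternary stereocentre, a defined silyloxy/methyl pattern, and a tether carrying C7, C9 and the boronate). The cycloaddition must close a seven-membered ring through the sp3 ring carbon. The norbornyl-to-pinyl shift runs against ring strain and depends on carbonyl formation to pull it, with competing shifts and deboronation.
- Comparison: on structure it forms the cage bonds earlier and corrects connectivity afterwards; on mechanism a pericyclic step and a cationic shift replace photochemistry; on step economy it is shorter after the key step and clearly longer before it.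

Key step: step 14

Remark on nomenclature: bicyclic and tricyclic compounds are named with the target locants (six-membered ring C10–C11–C1–C2–C3–C4, seven-membered ring C4–C5–C6–C7–C8–C9–C10, cyclobutane C4–C5–C11–C10); CIP descriptors refer to these locants.

Remark on the chemistry: 2,2-dimethylpent-4-en-1-ol, methacrolein, 3-methylbutanal and tiglic acid are taken as catalogue compounds.

## Route

Step 1
Reactants: 1 2,2-dimethylpent-4-en-1-ol
Product: 2 triethyl[(2,2-dimethylpent-4-en-1-yl)oxy]silane
Conditions: Et3SiCl, imidazole, CH2Cl2, 0 °C to rt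
Reagents that add atoms: chlorotriethylsilane, CC[Si](Cl)(CC)CC
Why: Silylation of a primary alcohol; the triethylsilyl ether is a weak Lewis base that should not compete for the boron catalyst of step 4, and it is removed by the mild acid of step 5.

Step 2
Reactants: 2 triethyl[(2,2-dimethylpent-4-en-1-yl)oxy]silane; 3 methacrolein (2-methylprop-2-enal)
Product: 4 (2E)-2,5,5-trimethyl-6-[(triethylsilyl)oxy]hex-2-enal
Conditions: second-generation Grubbs catalyst (5 mol%), methacrolein (5 equiv), CH2Cl2, 40 °C
Reagents that add atoms: none
Why: Olefin cross-metathesis of a terminal alkene with a 1,1-disubstituted electron-poor partner; the trisubstituted enal should form as the thermodynamically preferred E isomer, which fixes the later diene geometry, and loss of ethene drives the exchange.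

Step 3
Reactants: 4 (2E)-2,5,5-trimethyl-6-[(triethylsilyl)oxy]hex-2-enal
Product: 5 triethyl{[(4E)-2,2,5-trimethylhepta-4,6-dien-1-yl]oxy}silane
Conditions: Ph3PCH3Br, KOt-Bu, THF, 0 °C to rt
Reagents that add atoms: methyltriphenylphosphonium bromide, C[P+](c1ccccc1)(c1ccccc1)c1ccccc1.[Br-]
Why: Wittig methylenation; the non-stabilised ylide adds 1,2 to the enal and leaves the E trisubstituted alkene untouched, giving the (E)-1-alkyl-2-methylbuta-1,3-diene.

Step 4
Reactants: 5 triethyl{[(4E)-2,2,5-trimethylhepta-4,6-dien-1-yl]oxy}silane; 3 methacrolein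
Product: 6 (1S,2R)-2-{2,2-dimethyl-3-[(triethylsilyl)oxy]propyl}-1,3-dimethylcyclohex-3-ene-1-carbaldehyde (formyl group and side chain cis)
Conditions: (S)-B-(o-tolyl)oxazaborolidine from (S)-α,α-diphenylprolinol, Tf2NH (20 mol% each), methacrolein (2 equiv), CH2Cl2, −78 to −40 °C
Reagents that add atoms: none
Why: Enantioselective Diels–Alder reaction of a 2-substituted acrolein under cationic oxazaborolidine catalysis; the enal methylene bonds to the unhindered diene terminus C1 and C10 to the alkyl-bearing C4 (the 1-alkyl group and sterics should outweigh the opposing 2-methyl), the activated formyl group is expected endo and so cis to the side chain, and the catalyst shields one enal face so that the (1S,2R) adduct, C10 and C4 of the target, should result (the mirror-image catalyst is used if the facial sense proves opposite).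

Step 5
Reactants: 6 (1S,2R)-2-{2,2-dimethyl-3-[(triethylsilyl)oxy]propyl}-1,3-dimethylcyclohex-3-ene-1-carbaldehyde
Product: 8 1-[(1S,2R)-2-(3-hydroxy-2,2-dimethylpropyl)-1,3-dimethylcyclohex-3-en-1-yl]ethan-1-ol (both carbinol epimers), via silyl ether carbinol 7 (not isolated)
Conditions: MeMgBr, THF, −78 to 0 °C; aq. NH4Cl; then AcOH/THF/H2O, rt
Reagents that add atoms: methylmagnesium bromide, C[Mg]Br
Why: Grignard addition to a non-enolisable neopentylic aldehyde gives the carbinol as an epimer mixture that is oxidised away in step 6; dilute acetic acid then removes the primary triethylsilyl ether without touching the trisubstituted alkene.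

Step 6
Reactants: 8 1-[(1S,2R)-2-(3-hydroxy-2,2-dimethylpropyl)-1,3-dimethylcyclohex-3-en-1-yl]ethan-1-ol
Product: 9 3-[(1R,6S)-6-acetyl-2,6-dimethylcyclohex-2-en-1-yl]-2,2-dimethylpropanal
Conditions: (COCl)2, DMSO, CH2Cl2, −78 °C; Et3N, −78 to 0 °C
Reagents that add atoms: none
Why: Swern oxidation converts both alcohols at once through their alkoxysulfonium salts, so no hydroxy aldehyde (lactol) stage is exposed; neither new carbonyl has an epimerisable α-stereocentre.

Step 7
Reactants: 9 3-[(1R,6S)-6-acetyl-2,6-dimethylcyclohex-2-en-1-yl]-2,2-dimethylpropanal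
Product: 11 (4R,10S)-3,6,6,10-tetramethylbicyclo[5.4.0]undeca-2,7-dien-9-one (cis-fused), via aldol adduct 10 (not isolated)
Conditions: KOt-Bu (0.3 equiv), t-BuOH/THF, 0.02 M, 0 to 40 °C
Reagents that add atoms: none
Why: Intramolecular aldol condensation; the ketone can enolise only at C8 and the aldehyde not at all, so only the 7-(enolendo)-exo-trig closure of C8 onto C7 is open, and E1cB loss of water gives the conjugated cycloheptenone, erasing the uncontrolled C7 carbinol centre; dilution suppresses dimerisation and the cis fusion comes from 6.

Step 8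
Reactants: 11 (4R,10S)-3,6,6,10-tetramethylbicyclo[5.4.0]undeca-2,7-dien-9-one
Product: 13 (4R,7R,10S)-7-hydroxy-3,6,6,10-tetramethylbicyclo[5.4.0]undec-2-en-9-one, via pinacol boronate 12 (not isolated)
Conditions: CuCl (5 mol%), NaOt-Bu (10 mol%), (R,R)-QuinoxP* (6 mol%), B2pin2, MeOH, THF, rt; then NaBO3·4H2O, THF/H2O, rt
Reagents that add atoms: bis(pinacolato)diboron, CC1(C)OB(OC1(C)C)B1OC(C)(C)C(C)(C)O1 (boron of 12); sodium perborate, [Na+].[O-]OB=O (oxygen of 13)
Why: Copper-catalysed conjugate borylation of the enone, then oxidation of the C–B bond with retention; boron should go to C7 from the convex face of the cis-fused bicycle (the face of the C10 methyl and C4–H), and the chiral bisphosphine is chosen to reinforce that sense (its antipode is used if the matched sense proves opposite), giving 7R; the isolated C2=C3 alkene is inert.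

Step 9
Reactants: 13 (4R,7R,10S)-7-hydroxy-3,6,6,10-tetramethylbicyclo[5.4.0]undec-2-en-9-one; 14 3-methylbutanal
Product: 15 (4R,7R,9R,10S)-9-hydroxy-3,6,6,10-tetramethylbicyclo[5.4.0]undec-2-en-7-yl 3-methylbutanoate
Conditions: SmI2 (0.3 equiv), 3-methylbutanal (6 equiv), THF, −10 °C
Reagents that add atoms: none
Why: Evans–Tishchenko reduction; the C7 oxygen adds to the aldehyde, samarium bridges the hemiacetal and the C9 carbonyl, and hydride passes intramolecularly to C9 on the face of the C7 oxygen, so the new C9–OH is 1,3-trans to C7–O and the C7 oxygen leaves the step as the isovalerate.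

Step 10
Reactants: 15 (4R,7R,9R,10S)-9-hydroxy-3,6,6,10-tetramethylbicyclo[5.4.0]undec-2-en-7-yl 3-methylbutanoate; 16 tiglic acid, (2E)-2-methylbut-2-enoic acid
Product: 18 (4R,7R,9R,10S)-7-(3-methylbutanoyloxy)-3,6,6,10-tetramethylbicyclo[5.4.0]undec-2-en-9-yl (2E)-2-methylbut-2-enoate, via mixed anhydride 17 (not isolated)
Conditions: tiglic acid, 2,4,6-trichlorobenzoyl chloride, Et3N, toluene, rt; then 15, DMAP, toluene, 80 °C
Reagents that add atoms: none
Why: Yamaguchi esterification; the acylpyridinium formed from the mixed anhydride should overcome the hindrance of the neopentylic C9 alcohol, and the E geometry of the acid is retained under these conditions.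

Step 11
Reactants: 18 (4R,7R,9R,10S)-7-(3-methylbutanoyloxy)-3,6,6,10-tetramethylbicyclo[5.4.0]undec-2-en-9-yl (2E)-2-methylbut-2-enoate
Product: 19 (4R,7R,9R,10S)-7-(3-methylbutanoyloxy)-3,6,6,10-tetramethyl-1-oxobicyclo[5.4.0]undec-2-en-9-yl (2E)-2-methylbut-2-enoate
Conditions: Rh2(cap)4 (cap = caprolactamate, 1 mol%), t-BuOOH (70% in H2O, 5 equiv), 1,2-dichloroethane, 40 °C
Reagents that add atoms: tert-butyl hydroperoxide, CC(C)(C)OO
Why: Allylic oxidation in the tert-butylperoxyl radical manifold; hydrogen abstraction at the unhindered ring methylene C1 next to the CH end of the trisubstituted alkene (as at C7 of Δ5-steroids) and oxidation to the ketone should give the 3-methylcyclohex-2-enone, while the tertiary C4–H beside the quaternary carbon and the electron-poor tiglate react more slowly.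

Step 12
Reactants: 19 (4R,7R,9R,10S)-7-(3-methylbutanoyloxy)-3,6,6,10-tetramethyl-1-oxobicyclo[5.4.0]undec-2-en-9-yl (2E)-2-methylbut-2-enoate
Product: 20 (4R,7R,9R,10R,11RS)-11-hydroxy-7-(3-methylbutanoyloxy)-3,6,6,10-tetramethyl-1-oxobicyclo[5.4.0]undec-2-en-9-yl (2E)-2-methylbut-2-enoate
Conditions: LiN(SiMe3)2 (1.1 equiv), THF, −78 °C; 2-(phenylsulfonyl)-3-phenyloxaziridine, −78 °C; AcOH
Reagents that add atoms: 2-(phenylsulfonyl)-3-phenyloxaziridine, O=S(=O)(c1ccccc1)N1OC1c1ccccc1
Why: Kinetic deprotonation of the enone at the α' methylene C11 (far more acidic than the ester α-hydrogens; γ-deprotonation at C4 or the C3 methyl is the slower thermodynamic path), then oxygen transfer from the Davis oxaziridine; the new C11 centre is oxidised away in step 13.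

Step 13
Reactants: 20 (4R,7R,9R,10R,11RS)-11-hydroxy-7-(3-methylbutanoyloxy)-3,6,6,10-tetramethyl-1-oxobicyclo[5.4.0]undec-2-en-9-yl (2E)-2-methylbut-2-enoate
Product: 21 (4R,7R,9R,10S)-7-(3-methylbutanoyloxy)-3,6,6,10-tetramethyl-1,11-dioxobicyclo[5.4.0]undec-2-en-9-yl (2E)-2-methylbut-2-enoate (cis-fused ene-1,2-dione)
Conditions: Dess–Martin periodinane, CH2Cl2, 0 °C to rt
Reagents that add atoms: none
Why: Dess–Martin oxidation of the acyloin to the 1,2-dione without base, so C4–H (γ to C1) is not disturbed; the dione has no hydrogen at C10 and cannot enolise toward C11.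

Step 14
Reactants: 21 (4R,7R,9R,10S)-7-(3-methylbutanoyloxy)-3,6,6,10-tetramethyl-1,11-dioxobicyclo[5.4.0]undec-2-en-9-yl (2E)-2-methylbut-2-enoate
Product: 22 (4R,5R,7R,9R,10S,11S)-11-hydroxy-7-(3-methylbutanoyloxy)-3,6,6,10-tetramethyl-1-oxo tricycle with cyclobutane C4–C5–C11–C10, 9-yl (2E)-2-methylbut-2-enoate (the 11-hydroxy derivative of the target)
Conditions: hν (450 nm LEDs), degassed benzene, 0.005 M, 20 °C
Reagents that add atoms: none
Why: Visible light excites only the n–π* band of the ene-1,2-dione; in the triplet the C11 oxygen takes a hydrogen from C5 through the six-membered array O, C11, C10, C4, C5, H, and after spin inversion the C5 radical combines with the C11 hydroxy-radical centre. The closest known reaction type is the Norrish–Yang photocyclisation of ketones and 1,2-diketones to cyclobutanols. The four-membered ring is closed by radical–radical coupling across the 1,3-diaxial positions of the six-membered ring, which completes the bicyclo[3.1.1]heptane. C5 and C11 are set by topology: with the preset cis C4/C10 fusion and C6 held in the seven-membered ring, only one mode of bridging is possible. The step needs transfer from C5 and not from C8 (reachable through the equatorial C9 arm), from the C10 methyl or from C9–H (both reachable only by the conjugated C1 oxygen). Allylic strain with the C3 methyl should favour the half-chair with C5 pseudo-axial; C8–H is flanked by two acyloxy-bearing carbons and C9–H carries an acyloxy group, so both are polarity-deactivated toward the electrophilic oxygen, and the methyl hydrogens are primary. Fragmentation of the productive biradical would break the ring-fusion bond C4–C10, which lies near the nodal plane of the C11 radical orbital, so closure or harmless back-transfer should prevail. Because C9 is an ester and not a ketone, the cyclobutanol has no β-carbonyl and cannot open by retro-aldol, and at 450 nm neither the product enone nor the tiglate absorbs.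

Step 15
Reactants: 22 the 11-hydroxy tricycle of step 14
Product: 23 (4R,5R,7R,9R,10S,11S)-11-[(methoxyoxalyl)oxy] derivative of 22 (methyl oxalate of the bridgehead alcohol)
Conditions: ClC(O)CO2Me, pyridine, DMAP (cat.), CH2Cl2, 0 °C to rt
Reagents that add atoms: methyl chlorooxoacetate, COC(=O)C(=O)Cl
Why: Acylation of the exposed tertiary bridgehead hydroxyl by a very reactive acid chloride under weak base; elimination is impossible at the bridgehead, and the mild conditions avoid α-ketol rearrangement of the strained 1-acylcyclobutanol.

Step 16
Reactants: 23 the 11-methyl oxalate of step 15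
Product: 24 (4R,5S,7R,9R,10R,11R)-7-(3-methylbutanoyloxy)-3,6,6,10-tetramethyl-1-oxo tricycle with cyclobutane C4–C5–C11–C10, 9-yl (2E)-2-methylbut-2-enoate (the target, CNP0194415.1)
Conditions: Bu3SnH, AIBN, toluene, 110 °C (slow addition)
Reagents that add atoms: none
Why: Barton–McCombie-type radical deoxygenation of a tertiary methyl oxalate; stannyl radical addition, C–O scission to the bridgehead cyclobutyl σ-radical and hydrogen transfer from Bu3SnH give C11–H, whose configuration is dictated by the cage; a radical path is used because the C11–O bond is orthogonal to the C1 carbonyl π system, so ketyl-based cleavage would break the aligned cyclobutane bonds.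

## Compound list

1 | 2,2-dimethylpent-4-en-1-ol | C=CCC(C)(C)CO | starting material
2 | triethyl[(2,2-dimethylpent-4-en-1-yl)oxy]silane | C=CCC(C)(C)CO[Si](CC)(CC)CC | intermediate
3 | methacrolein (2-methylprop-2-enal) | C=C(C)C=O | starting material
4 | (2E)-2,5,5-trimethyl-6-[(triethylsilyl)oxy]hex-2-enal | O=C/C(C)=C/CC(C)(C)CO[Si](CC)(CC)CC | intermediate
5 | triethyl{[(4E)-2,2,5-trimethylhepta-4,6-dien-1-yl]oxy}silane | C=C/C(C)=C/CC(C)(C)CO[Si](CC)(CC)CC | intermediate
6 | (1S,2R)-2-{2,2-dimethyl-3-[(triethylsilyl)oxy]propyl}-1,3-dimethylcyclohex-3-ene-1-carbaldehyde | O=C[C@@]1(C)CCC=C(C)[C@H]1CC(C)(C)CO[Si](CC)(CC)CC | intermediate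
7 | 1-[(1S,2R)-2-{2,2-dimethyl-3-[(triethylsilyl)oxy]propyl}-1,3-dimethylcyclohex-3-en-1-yl]ethan-1-ol (carbinol epimers) | CC(O)[C@@]1(C)CCC=C(C)[C@H]1CC(C)(C)CO[Si](CC)(CC)CC | intermediate
8 | 1-[(1S,2R)-2-(3-hydroxy-2,2-dimethylpropyl)-1,3-dimethylcyclohex-3-en-1-yl]ethan-1-ol (carbinol epimers) | CC(O)[C@@]1(C)CCC=C(C)[C@H]1CC(C)(C)CO | intermediate
9 | 3-[(1R,6S)-6-acetyl-2,6-dimethylcyclohex-2-en-1-yl]-2,2-dimethylpropanal | CC(=O)[C@@]1(C)CCC=C(C)[C@H]1CC(C)(C)C=O | intermediate
10 | (4R,10S)-7-hydroxy-3,6,6,10-tetramethylbicyclo[5.4.0]undec-2-en-9-one (C7 epimers) | O=C1CC(O)C(C)(C)C[C@@H]2C(C)=CCC[C@]12C | intermediate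
11 | (4R,10S)-3,6,6,10-tetramethylbicyclo[5.4.0]undeca-2,7-dien-9-one | O=C1C=CC(C)(C)C[C@@H]2C(C)=CCC[C@]12C | intermediate
12 | (4R,7R,10S)-3,6,6,10-tetramethyl-7-(4,4,5,5-tetramethyl-1,3,2-dioxaborolan-2-yl)bicyclo[5.4.0]undec-2-en-9-one | O=C1C[C@@H](B3OC(C)(C)C(C)(C)O3)C(C)(C)C[C@@H]2C(C)=CCC[C@]12C | intermediate
13 | (4R,7R,10S)-7-hydroxy-3,6,6,10-tetramethylbicyclo[5.4.0]undec-2-en-9-one | O=C1C[C@@H](O)C(C)(C)C[C@@H]2C(C)=CCC[C@]12C | intermediate
14 | 3-methylbutanal | CC(C)CC=O | starting material
15 | (4R,7R,9R,10S)-9-hydroxy-3,6,6,10-tetramethylbicyclo[5.4.0]undec-2-en-7-yl 3-methylbutanoate | O[C@@H]1C[C@@H](OC(=O)CC(C)C)C(C)(C)C[C@@H]2C(C)=CCC[C@]12C | intermediate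
16 | tiglic acid, (2E)-2-methylbut-2-enoic acid | C/C=C(\C)C(=O)O | starting material
17 | (2E)-2-methylbut-2-enoic 2,4,6-trichlorobenzoic anhydride | C/C=C(\C)C(=O)OC(=O)c1c(Cl)cc(Cl)cc1Cl | intermediate
18 | (4R,7R,9R,10S)-7-(3-methylbutanoyloxy)-3,6,6,10-tetramethylbicyclo[5.4.0]undec-2-en-9-yl (2E)-2-methylbut-2-enoate | C/C=C(\C)C(=O)O[C@@H]1C[C@@H](OC(=O)CC(C)C)C(C)(C)C[C@@H]2C(C)=CCC[C@]12C | intermediate
19 | (4R,7R,9R,10S)-7-(3-methylbutanoyloxy)-3,6,6,10-tetramethyl-1-oxobicyclo[5.4.0]undec-2-en-9-yl (2E)-2-methylbut-2-enoate | C/C=C(\C)C(=O)O[C@@H]1C[C@@H](OC(=O)CC(C)C)C(C)(C)C[C@@H]2C(C)=CC(=O)C[C@]12C | intermediate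
20 | (4R,7R,9R,10R,11RS)-11-hydroxy-7-(3-methylbutanoyloxy)-3,6,6,10-tetramethyl-1-oxobicyclo[5.4.0]undec-2-en-9-yl (2E)-2-methylbut-2-enoate | C/C=C(\C)C(=O)O[C@@H]1C[C@@H](OC(=O)CC(C)C)C(C)(C)C[C@@H]2C(C)=CC(=O)C(O)[C@]12C | intermediate
21 | (4R,7R,9R,10S)-7-(3-methylbutanoyloxy)-3,6,6,10-tetramethyl-1,11-dioxobicyclo[5.4.0]undec-2-en-9-yl (2E)-2-methylbut-2-enoate | C/C=C(\C)C(=O)O[C@@H]1C[C@@H](OC(=O)CC(C)C)C(C)(C)C[C@@H]2C(C)=CC(=O)C(=O)[C@]12C | intermediate
22 | (4R,5R,7R,9R,10S,11S)-11-hydroxy tricycle (cyclobutane C4–C5–C11–C10), 1-oxo, 7-(3-methylbutanoate), 9-[(2E)-2-methylbut-2-enoate] | C/C=C(\C)C(=O)O[C@@H]1C[C@@H](OC(=O)CC(C)C)C(C)(C)[C@@H]2[C@@]3(O)C(=O)C=C(C)[C@@H]2[C@]31C | intermediate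
23 | (4R,5R,7R,9R,10S,11S)-11-[(methoxyoxalyl)oxy] derivative of 22 | C/C=C(\C)C(=O)O[C@@H]1C[C@@H](OC(=O)CC(C)C)C(C)(C)[C@@H]2[C@@]3(OC(=O)C(=O)OC)C(=O)C=C(C)[C@@H]2[C@]31C | intermediate
24 | (4R,5S,7R,9R,10R,11R)-7-(3-methylbutanoyloxy)-1-oxolongipin-2-en-9-yl (2E)-2-methylbut-2-enoate (CNP0194415.1) | C/C=C(\C)C(=O)O[C@@H]1C[C@@H](OC(=O)CC(C)C)C(C)(C)[C@@H]2[C@H]3C(=O)C=C(C)[C@@H]2[C@]31C | target

## Step count and least certain steps

Total: 16 steps. Longest linear sequence: 16 steps (1 to 24); 3, 14 and 16 enter as purchased partners.

**Step 14 (key step).** What may go wrong is hydrogen transfer at the wrong site, followed by closure or fragmentation of the wrong biradical: from C8 to the C11 oxygen through the equatorial C9 arm, or from the C10 methyl or C9–H to the conjugated C1 oxygen. The triplet dione may also add to, or isomerise, the tigloyl alkene. The fallback keeps the photocyclisation but takes the tiglate out of the irradiated molecule and makes C9 more electron-poor. It sets out from 15. Acylation with 2,2,2-trichloroethyl chloroformate and pyridine gives the C9 trichloroethyl carbonate F1. The conditions of steps 11 to 13 give the enone F2, the α'-hydroxy enone F3 and the ene-1,2-dione F4. Irradiation as in step 14 gives the cyclobutanol F5, zinc in acetic acid releases the 9,11-diol F6, and Yamaguchi tigloylation of the secondary C9 hydroxyl (the tertiary bridgehead hydroxyl should not react) returns to the route at 22.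

**Step 16.** The C–O scission may be slow, because the bridgehead cyclobutyl radical is a σ-radical that gains nothing from the neighbouring carbonyl. The stannyl adduct could then be reduced or revert, and stannyl radicals could add reversibly to the enone or the tiglate (E/Z drift). The fallback changes the radical precursor. From 22, NaN(SiMe3)2, CS2 and MeI at −78 °C give the S-methyl xanthate F7, which cannot undergo Chugaev elimination at a bridgehead. Thiophilic addition of the stannyl radical is then irreversible and the scission is driven by carbonyl formation; Bu3SnH with a high-temperature azo initiator in xylene at 130 °C returns to the route at 24.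

**Step 4.** The tethered functionality or the crowded diene may sequester the boron catalyst, and the enantiomeric excess or the endo preference may be eroded with an α-methyl enal. The fallback replaces catalytic enantiocontrol by resolution. From 5 and 3, cycloaddition with the achiral Lewis acid MeAlCl2 gives 6 together with its enantiomer F8. Condensation with (1R,2R)-N,N'-dimethyl-1,2-diphenylethane-1,2-diamine converts the pair into the diastereomeric imidazolidines F9 (from 6) and F10 (from F8), which are separated by chromatography. Brief aqueous acid on F9 returns to the route at 6.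

**Step 8.** Facial selectivity at C7 may be poor, since the resident stereocentres are remote and the neighbouring carbon is quaternary, and addition to the hindered β-carbon may be slow. The fallback sets the C7 oxygen by substrate-controlled epoxidation. From 11, nucleophilic epoxidation (t-BuOOH, DBU) on the convex face gives the 7,8-epoxy ketone F11, and SmI2 in THF/MeOH at −90 °C cleaves the α C–O bond to return to the route at 13.

**Step 9.** Retro-aldol opening of the samarium aldolate would scramble C7, hydride transfer to the neopentylic C9 carbonyl may be slow, and the acyl group may migrate from C7 to C9. The fallback separates acylation from reduction. From 13, isovaleryl chloride with pyridine at −20 °C gives the keto ester F12, and reagent-controlled reduction with (S)-2-methyl-CBS-oxazaborolidine and BH3·SMe2 (C10 as the large and C8 as the small ketone substituent) should deliver hydride to the face that gives the 9R alcohol, returning to the route at 15.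

## Further compounds

F1 | step 14 | (4R,7R,9R,10S)-7-(3-methylbutanoyloxy)-3,6,6,10-tetramethylbicyclo[5.4.0]undec-2-en-9-yl 2,2,2-trichloroethyl carbonate | O=C(OCC(Cl)(Cl)Cl)O[C@@H]1C[C@@H](OC(=O)CC(C)C)C(C)(C)C[C@@H]2C(C)=CCC[C@]12C
F2 | step 14 | 1-oxo derivative of F1 (enone) | O=C(OCC(Cl)(Cl)Cl)O[C@@H]1C[C@@H](OC(=O)CC(C)C)C(C)(C)C[C@@H]2C(C)=CC(=O)C[C@]12C
F3 | step 14 | 11-hydroxy-1-oxo derivative of F1 (C11 epimers) | O=C(OCC(Cl)(Cl)Cl)O[C@@H]1C[C@@H](OC(=O)CC(C)C)C(C)(C)C[C@@H]2C(C)=CC(=O)C(O)[C@]12C
F4 | step 14 | 1,11-dioxo derivative of F1 (ene-1,2-dione) | O=C(OCC(Cl)(Cl)Cl)O[C@@H]1C[C@@H](OC(=O)CC(C)C)C(C)(C)C[C@@H]2C(C)=CC(=O)C(=O)[C@]12C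
F5 | step 14 | 11-hydroxy tricyclic 9-(2,2,2-trichloroethyl carbonate) 7-(3-methylbutanoate) | O=C(OCC(Cl)(Cl)Cl)O[C@@H]1C[C@@H](OC(=O)CC(C)C)C(C)(C)[C@@H]2[C@@]3(O)C(=O)C=C(C)[C@@H]2[C@]31C
F6 | step 14 | 9,11-dihydroxy tricyclic enone 7-(3-methylbutanoate) | O[C@@H]1C[C@@H](OC(=O)CC(C)C)C(C)(C)[C@@H]2[C@@]3(O)C(=O)C=C(C)[C@@H]2[C@]31C
F7 | step 16 | O-(C11) S-methyl xanthate of 22 | C/C=C(\C)C(=O)O[C@@H]1C[C@@H](OC(=O)CC(C)C)C(C)(C)[C@@H]2[C@@]3(OC(=S)SC)C(=O)C=C(C)[C@@H]2[C@]31C
F8 | step 4 | (1R,2S)-2-{2,2-dimethyl-3-[(triethylsilyl)oxy]propyl}-1,3-dimethylcyclohex-3-ene-1-carbaldehyde (enantiomer of 6) | O=C[C@]1(C)CCC=C(C)[C@@H]1CC(C)(C)CO[Si](CC)(CC)CC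
F9 | step 4 | (4R,5R)-1,3-dimethyl-4,5-diphenylimidazolidine aminal of 6 | CN1[C@H](c2ccccc2)[C@@H](c2ccccc2)N(C)C1[C@@]3(C)CCC=C(C)[C@H]3CC(C)(C)CO[Si](CC)(CC)CC
F10 | step 4 | (4R,5R)-1,3-dimethyl-4,5-diphenylimidazolidine aminal of F8 | CN1[C@H](c2ccccc2)[C@@H](c2ccccc2)N(C)C1[C@]3(C)CCC=C(C)[C@@H]3CC(C)(C)CO[Si](CC)(CC)CC
F11 | step 8 | (4R,7S,8S,10S)-7,8-epoxy-3,6,6,10-tetramethylbicyclo[5.4.0]undec-2-en-9-one (epoxide on the face of the C10 methyl) | O=C1[C@H]2O[C@H]2C(C)(C)C[C@@H]3C(C)=CCC[C@]13C
F12 | step 9 | (4R,7R,10S)-3,6,6,10-tetramethyl-9-oxobicyclo[5.4.0]undec-2-en-7-yl 3-methylbutanoate | O=C1C[C@@H](OC(=O)CC(C)C)C(C)(C)C[C@@H]2C(C)=CCC[C@]12C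
A1 | alternative 1 | (2E,6E)-farnesyl diphosphate | CC(C)=CCC/C(C)=C/CC/C(C)=C/COP(=O)(O)OP(=O)(O)O
A2 | alternative 1 | α-longipinene | C1CCC(C)(C)[C@@H]2[C@H]3CC=C(C)[C@@H]2[C@]31C
A3 | alternative 2 | methyl 2,4-dibromo-2-methyl-3-oxocyclobutane-1-carboxylate (diastereomer mixture) | COC(=O)C1C(Br)C(=O)C1(C)Br
A4 | alternative 2 | (1E)-1-[(4-methoxybenzyl)oxy]-4-methyl-3-[(trimethylsilyl)oxy]penta-1,3-diene | COc1ccc(CO/C=C/C(O[Si](C)(C)C)=C(C)C)cc1
A5 | alternative 2 | bicyclo[4.1.1]oct-3-en-8-one with C7 silyl enol ether, C9 4-methoxybenzyl ether, C11 methyl ester | COc1ccc(CO[C@@H]2C=C(O[Si](C)(C)C)C(C)(C)[C@@H]3[C@@H](C(=O)OC)[C@@]2(C)C3=O)cc1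
A6 | alternative 3 | 5-methyl-5-(tethered alkenylboronate) 3-methyl-1-(triethylsilyloxy)cyclopenta-1,3-diene with C7 isovalerate and C9 tert-butyldimethylsilyl ether | CC(C)CC(=O)O[C@H](C[C@@H](O[Si](C)(C)C(C)(C)C)[C@@]1(C)C(O[Si](CC)(CC)CC)=CC(C)=C1)C(C)(C)/C=C/B2OC(C)(C)C(C)(C)O2
A7 | alternative 3 | tricyclic norbornene with bridgehead triethylsilyl ether and endo C11 pinacol boronate | [C@]12(O[Si](CC)(CC)CC)C=C(C)[C@H]3[C@H](C(C)(C)[C@H](OC(=O)CC(C)C)C[C@@H](O[Si](C)(C)C(C)(C)C)[C@@]13C)[C@H]2B4OC(C)(C)C(C)(C)O4
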